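## Retrosynthetic overview

1. Feature used: the C4 carbonyl carbon of ring C is bonded to C4a of ring A, which lies between C5 (carrying OMe) and C8a (carrying O1). O1 is bonded to the C2 stereocentre, so C4 is tethered to O1 through C2–C3 and an aryl anion at C4a can reach an acyl group at C4.
2. Key disconnection C4–C4a: bromine–lithium exchange at C4a of aryl ether 24 and 6-exo attack on its Weinreb amide close ring C, the only ring made in the route (rings A and B come from arenes).
3. O1–C2: Mitsunobu inversion of the (R)-β-hydroxy Weinreb amide 23 (ring B, from 2,4-dihydroxybenzaldehyde by aldol, oxidation and asymmetric hydrogenation) with bromophenol 18.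
4. Ring A piece 18 from 5-methoxyresorcinol: formylation tells the two phenols apart, the C6 side chain comes from an Evans prenylation and MeMgBr, and the C4a bromine from lithiation between OMOM and OMe.
5. Last step: pyridine-buffered HF removes all silyl groups.

Key step: step 17

Remark: ring A positions are named by flavanone numbering (O1, C4a, C5–C8, C8a) in all intermediates. O7 carries TIPS because it must survive methoxide, Grignard and n-BuLi conditions and shield C8. Regio- and diastereomeric by-products are taken to be separable by chromatography.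

## Route

Step 1
Reactants: 1 5-methoxyresorcinol
Product: 3 2,4-dihydroxy-6-methoxybenzaldehyde, via iminium chloride 2 (not isolated)
Conditions: POCl3, DMF, MeCN, 0 °C to rt; then H2O, 50 °C
Reagents that add atoms: N,N-dimethylformamide CN(C)C=O; water O
Why: Vilsmeier–Haack formylation should go para to one hydroxyl and ortho to the methoxy group, which desymmetrises 1 so that the para hydroxyl becomes O1, the chelated ortho hydroxyl becomes O7 and the formyl carbon becomes the C6 benzylic carbon.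

Step 2
Reactants: 3 2,4-dihydroxy-6-methoxybenzaldehyde
Product: 4 2-hydroxy-6-methoxy-4-(methoxymethoxy)benzaldehyde
Conditions: MOMCl (1.05 equiv), i-Pr2NEt, CH2Cl2, 0 °C
Reagents that add atoms: chloromethyl methyl ether COCCl
Why: O-alkylation (MOM ether formation) should be selective for the more acidic, non-chelated para hydroxyl because the ortho hydroxyl is held in a hydrogen bond to the aldehyde, and the MOM group later directs lithiation to C4a.

Step 3
Reactants: 4 2-hydroxy-6-methoxy-4-(methoxymethoxy)benzaldehyde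
Product: 5 2-methoxy-4-(methoxymethoxy)-6-(triisopropylsilyloxy)benzaldehyde
Conditions: TIPSCl, imidazole, DMAP (cat.), DMF, 40 °C
Reagents that add atoms: triisopropylsilyl chloride CC(C)[Si](Cl)(C(C)C)C(C)C
Why: imidazole-promoted silylation of the remaining phenol gives a base- and alkyllithium-stable TIPS ether on O7 that later shields C8.

Step 4
Reactants: 5 2-methoxy-4-(methoxymethoxy)-6-(triisopropylsilyloxy)benzaldehyde
Product: 6 benzyl (E)-3-[2-methoxy-4-(methoxymethoxy)-6-(triisopropylsilyloxy)phenyl]prop-2-enoate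
Conditions: Ph3P=CHCO2Bn, toluene, 100 °C
Reagents that add atoms: benzyl (triphenylphosphoranylidene)acetate O=C(C=P(c1ccccc1)(c1ccccc1)c1ccccc1)OCc1ccccc1
Why: Wittig olefination with a stabilised ylide gives the (E)-cinnamate and brings in the two carbons that become the side-chain stereocentre and the carbinol carbon, as an ester that can be cleaved without base.

Step 5
Reactants: 6 benzyl (E)-3-[2-methoxy-4-(methoxymethoxy)-6-(triisopropylsilyloxy)phenyl]prop-2-enoate
Product: 7 3-[2-methoxy-4-(methoxymethoxy)-6-(triisopropylsilyloxy)phenyl]propanoic acid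
Conditions: H2 (1 atm), 10% Pd/C, EtOAc, rt
Reagents that add atoms: none
Why: heterogeneous catalytic hydrogenation saturates the cinnamate double bond and hydrogenolyses the benzyl ester in one operation, leaving the MOM and aryl silyl ethers untouched.

Step 6
Reactants: 7 3-[2-methoxy-4-(methoxymethoxy)-6-(triisopropylsilyloxy)phenyl]propanoic acid
Product: 9 (4S)-4-benzyl-3-{3-[2-methoxy-4-(methoxymethoxy)-6-(triisopropylsilyloxy)phenyl]propanoyl}-1,3-oxazolidin-2-one, via mixed pivalic anhydride 8 (not isolated)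
Conditions: PivCl, Et3N, THF, −20 °C; then (S)-4-benzyl-2-oxazolidinone, LiCl, −20 °C to rt
Reagents that add atoms: (S)-4-benzyl-1,3-oxazolidin-2-one O=C1N[C@@H](Cc2ccccc2)CO1
Why: N-acylation of the Evans auxiliary through the mixed anhydride works because the pivaloyl carbonyl is shielded and the oxazolidinone attacks the arylpropanoyl carbonyl.

Step 7
Reactants: 9 (4S)-4-benzyl-3-{3-[2-methoxy-4-(methoxymethoxy)-6-(triisopropylsilyloxy)phenyl]propanoyl}-1,3-oxazolidin-2-one; 10 prenyl bromide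
Product: 12 (4S)-4-benzyl-3-[(2S)-2-{[2-methoxy-4-(methoxymethoxy)-6-(triisopropylsilyloxy)phenyl]methyl}-5-methylhex-4-enoyl]-1,3-oxazolidin-2-one, via sodium enolate 11 (not isolated)
Conditions: NaHMDS, THF, −78 °C; then prenyl bromide, −78 to −40 °C
Reagents that add atoms: none
Why: Evans asymmetric alkylation, in which the chelated sodium (Z)-enolate is prenylated on the face opposite the C4 benzyl group, should set the (S) side-chain stereocentre (priorities acyl > ArCH2 > prenyl CH2).

Step 8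
Reactants: 12 (4S)-4-benzyl-3-[(2S)-2-{[2-methoxy-4-(methoxymethoxy)-6-(triisopropylsilyloxy)phenyl]methyl}-5-methylhex-4-enoyl]-1,3-oxazolidin-2-one
Product: 13 methyl (2S)-2-{[2-methoxy-4-(methoxymethoxy)-6-(triisopropylsilyloxy)phenyl]methyl}-5-methylhex-4-enoate
Conditions: MeMgBr, MeOH, CH2Cl2, 0 °C
Reagents that add atoms: methanol CO
Why: transesterification with methoxymagnesium bromide at the exocyclic imide carbonyl releases the methyl ester and the auxiliary without epimerising the alpha stereocentre or cleaving the aryl TIPS ether.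

Step 9
Reactants: 13 methyl (2S)-2-{[2-methoxy-4-(methoxymethoxy)-6-(triisopropylsilyloxy)phenyl]methyl}-5-methylhex-4-enoate
Product: 14 (3S)-3-{[2-methoxy-4-(methoxymethoxy)-6-(triisopropylsilyloxy)phenyl]methyl}-2,6-dimethylhept-5-en-2-ol
Conditions: MeMgBr (4 equiv), THF, 0 °C to rt; aq NH4Cl
Reagents that add atoms: methylmagnesium bromide C[Mg]Br
Why: double Grignard addition to the ester builds the tertiary carbinol of the 2-hydroxypropan-2-yl group, and addition is faster than alpha deprotonation, so the adjacent stereocentre is kept.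

Step 10
Reactants: 14 (3S)-3-{[2-methoxy-4-(methoxymethoxy)-6-(triisopropylsilyloxy)phenyl]methyl}-2,6-dimethylhept-5-en-2-ol
Product: 16 (3S)-3-{[3-bromo-2-methoxy-4-(methoxymethoxy)-6-(triisopropylsilyloxy)phenyl]methyl}-2,6-dimethylhept-5-en-2-ol, via dilithio species 15 (not isolated)
Conditions: n-BuLi (2.4 equiv), THF, 0 °C; then BrCCl2CCl2Br, −78 °C to rt; aq NH4Cl
Reagents that add atoms: 1,2-dibromo-1,1,2,2-tetrachloroethane BrC(Cl)(Cl)C(Cl)(Cl)Br
Why: directed ortho-metalation, after deprotonation of the hydroxyl, should lithiate the only ring position flanked by two oxygen directors (between OMOM and OMe, the future C4a) because the other free position is shielded by the non-coordinating TIPS ether, and the aryllithium is then brominated by the positive-bromine donor.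

Step 11
Reactants: 16 (3S)-3-{[3-bromo-2-methoxy-4-(methoxymethoxy)-6-(triisopropylsilyloxy)phenyl]methyl}-2,6-dimethylhept-5-en-2-ol
Product: 18 2-bromo-3-methoxy-4-[(2S)-5-methyl-2-(2-triethylsilyloxypropan-2-yl)hex-4-en-1-yl]-5-(triisopropylsilyloxy)phenol, via bis(triethylsilyl) ether 17 (not isolated)
Conditions: TESOTf (4 equiv), 2,2′-bipyridyl, CH2Cl2, 0 °C to rt; then MeOH, K2CO3, 0 °C
Reagents that add atoms: triethylsilyl trifluoromethanesulfonate CC[Si](CC)(CC)OS(=O)(=O)C(F)(F)F
Why: silyl triflate with 2,2′-bipyridyl silylates the tertiary alcohol and exchanges the aromatic MOM acetal for an aryl triethylsilyl ether without acid, and base-catalysed methanolysis then cleaves only the labile bromine-flanked aryl TES ether, leaving the alkyl TES and aryl TIPS ethers.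

Step 12
Reactants: 19 2,4-dihydroxybenzaldehyde
Product: 20 2,4-bis(tert-butyldimethylsilyloxy)benzaldehyde
Conditions: TBSCl (2.4 equiv), imidazole, DMF, rt
Reagents that add atoms: tert-butyldimethylsilyl chloride CC(C)(C)[Si](C)(C)Cl
Why: standard imidazole-promoted silylation of both phenols gives ethers that tolerate t-BuLi at low temperature and are weaker donors than alkyl ethers.

Step 13
Reactants: 20 2,4-bis(tert-butyldimethylsilyloxy)benzaldehyde
Product: 21 rac-3-[2,4-bis(tert-butyldimethylsilyloxy)phenyl]-3-hydroxy-N-methoxy-N-methylpropanamide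
Conditions: MeC(O)N(OMe)Me, LDA, THF, −78 °C; then 20, −78 °C; AcOH quench at −78 °C
Reagents that add atoms: N-methoxy-N-methylacetamide CC(=O)N(C)OC
Why: aldol addition of the lithium enolate of the Weinreb acetamide to the aldehyde, quenched cold so that the lithium aldolate does not take over the ortho silyl group, gives the racemic β-hydroxy amide.

Step 14
Reactants: 21 rac-3-[2,4-bis(tert-butyldimethylsilyloxy)phenyl]-3-hydroxy-N-methoxy-N-methylpropanamide
Product: 22 3-[2,4-bis(tert-butyldimethylsilyloxy)phenyl]-N-methoxy-N-methyl-3-oxopropanamide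
Conditions: Dess–Martin periodinane, CH2Cl2, rt
Reagents that add atoms: none
Why: Dess–Martin oxidation converts the secondary benzylic alcohol into the β-keto amide under near-neutral conditions that spare the aryl silyl ethers.

Step 15
Reactants: 22 3-[2,4-bis(tert-butyldimethylsilyloxy)phenyl]-N-methoxy-N-methyl-3-oxopropanamide
Product: 23 (3R)-3-[2,4-bis(tert-butyldimethylsilyloxy)phenyl]-3-hydroxy-N-methoxy-N-methylpropanamide
Conditions: H2 (50 atm), RuCl2[(S)-BINAP](dmf)n (1 mol %), EtOH, 50 °C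
Reagents that add atoms: none
Why: Noyori asymmetric hydrogenation, in which the β-keto amide chelates divalent ruthenium through both carbonyl oxygens, should give the (R)-carbinol with the (S)-BINAP complex (the sense that gives (R)-3-aryl-3-hydroxypropanoates from aroylacetates).

Step 16
Reactants: 18 2-bromo-3-methoxy-4-[(2S)-5-methyl-2-(2-triethylsilyloxypropan-2-yl)hex-4-en-1-yl]-5-(triisopropylsilyloxy)phenol; 23 (3R)-3-[2,4-bis(tert-butyldimethylsilyloxy)phenyl]-3-hydroxy-N-methoxy-N-methylpropanamide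
Product: 24 (3S)-3-[2,4-bis(tert-butyldimethylsilyloxy)phenyl]-3-{2-bromo-3-methoxy-4-[(2S)-5-methyl-2-(2-triethylsilyloxypropan-2-yl)hex-4-en-1-yl]-5-(triisopropylsilyloxy)phenoxy}-N-methoxy-N-methylpropanamide
Conditions: PPh3, DIAD, toluene, −20 °C to rt
Reagents that add atoms: none
Why: Mitsunobu etherification, in which the acidic ortho-bromophenol displaces the oxyphosphonium of the benzylic alcohol by SN2 with inversion, should turn (R)-23 into the (S)-ether that becomes C2; silyl ethers on ring B and a non-polar solvent at low temperature disfavour ionisation.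

Step 17
Reactants: 24 (3S)-3-[2,4-bis(tert-butyldimethylsilyloxy)phenyl]-3-{2-bromo-3-methoxy-4-[(2S)-5-methyl-2-(2-triethylsilyloxypropan-2-yl)hex-4-en-1-yl]-5-(triisopropylsilyloxy)phenoxy}-N-methoxy-N-methylpropanamide
Product: 27 (2S)-2-[2,4-bis(tert-butyldimethylsilyloxy)phenyl]-5-methoxy-6-[(2S)-5-methyl-2-(2-triethylsilyloxypropan-2-yl)hex-4-en-1-yl]-7-(triisopropylsilyloxy)-2,3-dihydro-4H-chromen-4-one, via aryllithium 25 (not isolated), via lithium hemiaminal alkoxide 26 (not isolated)
Conditions: t-BuLi (2.1 equiv), THF, −100 °C, then −78 °C; sat. aq NH4Cl, −78 °C to rt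
Reagents that add atoms: none
Why: At −100 °C t-BuLi should exchange the C4a bromine faster than it deprotonates C3 or adds to the amide, the second equivalent destroying the tert-butyl bromide, to give aryllithium 25 flanked by the C5 methoxy and O1 oxygens. The C4a carbanion attacks the tethered N-methoxy-N-methyl amide carbonyl in a 6-exo-trig closure that forms the C4–C4a bond and ring C, and the lithium-chelated tetrahedral adduct 26 survives until the cold quench, so no ketone is exposed to base and no second addition occurs. The closest known reaction type is the Parham cyclisation of ortho-bromoaryl ethers carrying a tethered Weinreb amide to chroman-4-ones. No stereocentre is created: C2 (S, from step 16) and the side-chain centre (S, from step 7) are spectators, and the hemiaminal carbon of 26 becomes the sp2 ketone carbon on work-up. Site selectivity (C4a, not C8) is fixed by the bromine placed in step 10, and the step needs exchange and closure to outrun formation of a C3 anion that would expel the ring A aryloxide, which the low temperature, the fast exchange of an aryl bromide with t-BuLi and the chelation-assisted intramolecular acyl transfer should secure. No silyl ether is ortho to the lithiated carbon, so no silyl shift to carbon can intervene.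

Step 18
Reactants: 27 (2S)-2-[2,4-bis(tert-butyldimethylsilyloxy)phenyl]-5-methoxy-6-[(2S)-5-methyl-2-(2-triethylsilyloxypropan-2-yl)hex-4-en-1-yl]-7-(triisopropylsilyloxy)-2,3-dihydro-4H-chromen-4-one
Product: 28 (2S)-2-(2,4-dihydroxyphenyl)-7-hydroxy-6-[(2S)-2-(2-hydroxypropan-2-yl)-5-methylhex-4-en-1-yl]-5-methoxy-2,3-dihydro-4H-chromen-4-one
Conditions: HF·pyridine, pyridine, THF, 0 °C to rt
Reagents that add atoms: none
Why: fluoride-mediated desilylation with pyridine-buffered HF should remove the two aryl TBS, the aryl TIPS and the tertiary TES ethers under mildly acidic conditions that neither open the flavanone to the chalcone (which would racemise C2) nor ionise the tertiary alcohol.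

## Compound list

1 | 5-methoxyresorcinol | COc1cc(O)cc(O)c1 | starting material
2 | N-[(2,4-dihydroxy-6-methoxyphenyl)methylidene]-N-methylmethanaminium chloride (step 1, not isolated) | C[N+](C)=Cc1c(O)cc(O)cc1OC.[Cl-] | intermediate
3 | 2,4-dihydroxy-6-methoxybenzaldehyde | O=Cc1c(O)cc(O)cc1OC | intermediate
4 | 2-hydroxy-6-methoxy-4-(methoxymethoxy)benzaldehyde | O=Cc1c(O)cc(OCOC)cc1OC | intermediate
5 | 2-methoxy-4-(methoxymethoxy)-6-(triisopropylsilyloxy)benzaldehyde | O=Cc1c(O[Si](C(C)C)(C(C)C)C(C)C)cc(OCOC)cc1OC | intermediate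
6 | benzyl (E)-3-[2-methoxy-4-(methoxymethoxy)-6-(triisopropylsilyloxy)phenyl]prop-2-enoate | O=C(/C=C/c1c(O[Si](C(C)C)(C(C)C)C(C)C)cc(OCOC)cc1OC)OCc1ccccc1 | intermediate
7 | 3-[2-methoxy-4-(methoxymethoxy)-6-(triisopropylsilyloxy)phenyl]propanoic acid | OC(=O)CCc1c(O[Si](C(C)C)(C(C)C)C(C)C)cc(OCOC)cc1OC | intermediate
8 | mixed anhydride of 7 with pivalic acid (step 6, not isolated) | CC(C)(C)C(=O)OC(=O)CCc1c(O[Si](C(C)C)(C(C)C)C(C)C)cc(OCOC)cc1OC | intermediate
9 | (4S)-4-benzyl-3-{3-[2-methoxy-4-(methoxymethoxy)-6-(triisopropylsilyloxy)phenyl]propanoyl}-1,3-oxazolidin-2-one | O=C(CCc1c(O[Si](C(C)C)(C(C)C)C(C)C)cc(OCOC)cc1OC)N1[C@@H](Cc2ccccc2)COC1=O | intermediate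
10 | prenyl bromide (1-bromo-3-methylbut-2-ene) | CC(C)=CCBr | starting material
11 | sodium (Z)-enolate of 9 (step 7, not isolated) | [Na+].[O-]/C(=C\Cc1c(O[Si](C(C)C)(C(C)C)C(C)C)cc(OCOC)cc1OC)N1[C@@H](Cc2ccccc2)COC1=O | intermediate
12 | (4S)-4-benzyl-3-[(2S)-2-{[2-methoxy-4-(methoxymethoxy)-6-(triisopropylsilyloxy)phenyl]methyl}-5-methylhex-4-enoyl]-1,3-oxazolidin-2-one | COc1cc(OCOC)cc(O[Si](C(C)C)(C(C)C)C(C)C)c1C[C@H](CC=C(C)C)C(=O)N1[C@@H](Cc2ccccc2)COC1=O | intermediate
13 | methyl (2S)-2-{[2-methoxy-4-(methoxymethoxy)-6-(triisopropylsilyloxy)phenyl]methyl}-5-methylhex-4-enoate | COc1cc(OCOC)cc(O[Si](C(C)C)(C(C)C)C(C)C)c1C[C@H](CC=C(C)C)C(=O)OC | intermediate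
14 | (3S)-3-{[2-methoxy-4-(methoxymethoxy)-6-(triisopropylsilyloxy)phenyl]methyl}-2,6-dimethylhept-5-en-2-ol | COc1cc(OCOC)cc(O[Si](C(C)C)(C(C)C)C(C)C)c1C[C@H](CC=C(C)C)C(C)(C)O | intermediate
15 | lithium alkoxide of 14 lithiated at the ring carbon between OMOM and OMe (step 10, not isolated) | COc1c([Li])c(OCOC)cc(O[Si](C(C)C)(C(C)C)C(C)C)c1C[C@H](CC=C(C)C)C(C)(C)O[Li] | intermediate
16 | (3S)-3-{[3-bromo-2-methoxy-4-(methoxymethoxy)-6-(triisopropylsilyloxy)phenyl]methyl}-2,6-dimethylhept-5-en-2-ol | COc1c(Br)c(OCOC)cc(O[Si](C(C)C)(C(C)C)C(C)C)c1C[C@H](CC=C(C)C)C(C)(C)O | intermediate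
17 | aryl and tertiary-alkyl bis(triethylsilyl) ether of the bromophenol (step 11, not isolated) | COc1c(Br)c(O[Si](CC)(CC)CC)cc(O[Si](C(C)C)(C(C)C)C(C)C)c1C[C@H](CC=C(C)C)C(C)(C)O[Si](CC)(CC)CC | intermediate
18 | 2-bromo-3-methoxy-4-[(2S)-5-methyl-2-(2-triethylsilyloxypropan-2-yl)hex-4-en-1-yl]-5-(triisopropylsilyloxy)phenol | COc1c(Br)c(O)cc(O[Si](C(C)C)(C(C)C)C(C)C)c1C[C@H](CC=C(C)C)C(C)(C)O[Si](CC)(CC)CC | intermediate
19 | 2,4-dihydroxybenzaldehyde | O=Cc1ccc(O)cc1O | starting material
20 | 2,4-bis(tert-butyldimethylsilyloxy)benzaldehyde | O=Cc1ccc(O[Si](C)(C)C(C)(C)C)cc1O[Si](C)(C)C(C)(C)C | intermediate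
21 | rac-3-[2,4-bis(tert-butyldimethylsilyloxy)phenyl]-3-hydroxy-N-methoxy-N-methylpropanamide | CON(C)C(=O)CC(O)c1ccc(O[Si](C)(C)C(C)(C)C)cc1O[Si](C)(C)C(C)(C)C | intermediate
22 | 3-[2,4-bis(tert-butyldimethylsilyloxy)phenyl]-N-methoxy-N-methyl-3-oxopropanamide | CON(C)C(=O)CC(=O)c1ccc(O[Si](C)(C)C(C)(C)C)cc1O[Si](C)(C)C(C)(C)C | intermediate
23 | (3R)-3-[2,4-bis(tert-butyldimethylsilyloxy)phenyl]-3-hydroxy-N-methoxy-N-methylpropanamide | CON(C)C(=O)C[C@H](c1ccc(O[Si](C)(C)C(C)(C)C)cc1O[Si](C)(C)C(C)(C)C)O | intermediate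
24 | (3S)-3-[2,4-bis(tert-butyldimethylsilyloxy)phenyl]-3-{2-bromo-3-methoxy-4-[(2S)-5-methyl-2-(2-triethylsilyloxypropan-2-yl)hex-4-en-1-yl]-5-(triisopropylsilyloxy)phenoxy}-N-methoxy-N-methylpropanamide | CON(C)C(=O)C[C@@H](c1ccc(O[Si](C)(C)C(C)(C)C)cc1O[Si](C)(C)C(C)(C)C)Oc1cc(O[Si](C(C)C)(C(C)C)C(C)C)c(C[C@H](CC=C(C)C)C(C)(C)O[Si](CC)(CC)CC)c(OC)c1Br | intermediate
25 | aryllithium from 24, lithium in place of bromine at C4a (step 17, not isolated) | CON(C)C(=O)C[C@@H](c1ccc(O[Si](C)(C)C(C)(C)C)cc1O[Si](C)(C)C(C)(C)C)Oc1cc(O[Si](C(C)C)(C(C)C)C(C)C)c(C[C@H](CC=C(C)C)C(C)(C)O[Si](CC)(CC)CC)c(OC)c1[Li] | intermediate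
26 | lithium alkoxide of the cyclic C4 N-methoxy-N-methyl hemiaminal (step 17, not isolated) | COc1c(C[C@H](CC=C(C)C)C(C)(C)O[Si](CC)(CC)CC)c(O[Si](C(C)C)(C(C)C)C(C)C)cc2c1C([O-])(N(C)OC)C[C@@H](c1ccc(O[Si](C)(C)C(C)(C)C)cc1O[Si](C)(C)C(C)(C)C)O2.[Li+] | intermediate
27 | (2S)-2-[2,4-bis(tert-butyldimethylsilyloxy)phenyl]-5-methoxy-6-[(2S)-5-methyl-2-(2-triethylsilyloxypropan-2-yl)hex-4-en-1-yl]-7-(triisopropylsilyloxy)-2,3-dihydro-4H-chromen-4-one | COc1c(C[C@H](CC=C(C)C)C(C)(C)O[Si](CC)(CC)CC)c(O[Si](C(C)C)(C(C)C)C(C)C)cc2c1C(=O)C[C@@H](c1ccc(O[Si](C)(C)C(C)(C)C)cc1O[Si](C)(C)C(C)(C)C)O2 | intermediate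
28 | (2S)-2-(2,4-dihydroxyphenyl)-7-hydroxy-6-[(2S)-2-(2-hydroxypropan-2-yl)-5-methylhex-4-en-1-yl]-5-methoxy-2,3-dihydro-4H-chromen-4-one | COc1c(C[C@H](CC=C(C)C)C(C)(C)O)c(O)cc2c1C(=O)C[C@@H](c1ccc(O)cc1O)O2 | target

## Step count and risks

Total step count: 18. Longest linear sequence: 14 steps (steps 1–11, then 16, 17 and 18).

Steps most likely to fail:

1. Step 17 (ring closure). Proton transfer may compete with ring closure: the aryllithium or t-BuLi removes a C3 proton next to the amide, the enolate expels the ring A aryloxide, and the tether is cut before the C4–C4a bond forms. Slow exchange would also let t-BuLi attack the amide. Fallback (sets out from 16 and 23, comes back at 27): the C4–C4a bond is made between the two fragments before O1 is joined to C2, so no aryloxide sits beta to an enolisable carbonyl during the anionic step. The tertiary hydroxyl of 16 is silylated (TESCl, imidazole, DMAP, DMF, 40 °C) to give the MOM-protected aryl bromide F1. Bromine–lithium exchange (n-BuLi, THF, −78 °C) and addition of the aryllithium to 23, held as its chloromagnesium alkoxide (i-PrMgCl, THF, −40 °C), should give the (R)-β-hydroxy aryl ketone F2. The aromatic MOM ether is removed (TMSOTf, 2,2′-bipyridyl, MeCN, 0 °C; then water) to give the 2-hydroxyaryl β-hydroxy ketone F3. An intramolecular Mitsunobu etherification (PPh3, DIAD, THF, 0 °C) then closes ring C at O1–C2 with inversion of the (R)-carbinol and gives 27.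

2. Step 16 (Mitsunobu). The oxyphosphonium of the electron-rich benzylic carbinol may ionise to a silyloxy-stabilised cation, with loss of configuration, or lose Ph3PO by elimination towards the cinnamamide. Fallback (sets out from 20 and 18, comes back at 24): the O1–C2 bond and the C2 configuration are made by catalyst control, not by substitution at a preformed carbinol. Horner–Wadsworth–Emmons olefination of 20 (triethyl phosphonoacetate, NaH, THF) gives the ethyl (E)-cinnamate F4, DIBAL-H (CH2Cl2, −78 °C) the (E)-cinnamyl alcohol F5, and ClCO2Me with pyridine the methyl carbonate F6. Iridium-catalysed enantioselective allylic etherification of F6 with the sodium phenoxide of 18 ([Ir(cod)Cl]2, BINOL-derived N,N-bis(1-phenylethyl)phosphoramidite, THF, 50 °C) should give the branched allyl aryl ether F7. The ligand antipode that delivers the (S)-ether is not assigned here and would be fixed on a model phenoxide. Hydroboration of the vinyl group with 9-BBN and oxidation (NaBO3·4H2O) gives the primary alcohol F8, TEMPO with PhI(OAc)2 in MeCN–water the carboxylic acid F9, and coupling with MeONHMe·HCl (EDC·HCl, i-Pr2NEt, CH2Cl2) returns 24.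

3. Step 10 (lithiation and bromination). Metalation may occur at the wrong site (C8 next to the silyl ether, or the benzylic CH2), or n-BuLi may attack silicon, so that bromine does not end up at C4a. Fallback (sets out from 14, comes back at 18): bromine is put in by electrophilic substitution directed by the free O1 hydroxyl. 14 is treated with TESOTf and 2,2′-bipyridyl (CH2Cl2, 0 °C to rt) to give the bis(triethylsilyl) ether F10, and K2CO3 in MeOH at 0 °C frees the phenol F11. NBS with catalytic i-Pr2NH (CH2Cl2, −78 °C) should brominate ortho to the hydroxyl at the position next to OMe, because the other ortho position lies under the TIPS ether and the para position carries the side chain, and this gives 18.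

## Further compounds

F1 | step 17 | triethyl{[(3S)-3-{[3-bromo-2-methoxy-4-(methoxymethoxy)-6-(triisopropylsilyloxy)phenyl]methyl}-2,6-dimethylhept-5-en-2-yl]oxy}silane | COc1c(Br)c(OCOC)cc(O[Si](C(C)C)(C(C)C)C(C)C)c1C[C@H](CC=C(C)C)C(C)(C)O[Si](CC)(CC)CC
F2 | step 17 | (3R)-3-[2,4-bis(tert-butyldimethylsilyloxy)phenyl]-3-hydroxy-1-{2-methoxy-6-(methoxymethoxy)-3-[(2S)-5-methyl-2-(2-triethylsilyloxypropan-2-yl)hex-4-en-1-yl]-4-(triisopropylsilyloxy)phenyl}propan-1-one | COCOc1cc(O[Si](C(C)C)(C(C)C)C(C)C)c(C[C@H](CC=C(C)C)C(C)(C)O[Si](CC)(CC)CC)c(OC)c1C(=O)C[C@H](c1ccc(O[Si](C)(C)C(C)(C)C)cc1O[Si](C)(C)C(C)(C)C)O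
F3 | step 17 | (3R)-3-[2,4-bis(tert-butyldimethylsilyloxy)phenyl]-3-hydroxy-1-{6-hydroxy-2-methoxy-3-[(2S)-5-methyl-2-(2-triethylsilyloxypropan-2-yl)hex-4-en-1-yl]-4-(triisopropylsilyloxy)phenyl}propan-1-one | COc1c(C[C@H](CC=C(C)C)C(C)(C)O[Si](CC)(CC)CC)c(O[Si](C(C)C)(C(C)C)C(C)C)cc(O)c1C(=O)C[C@H](c1ccc(O[Si](C)(C)C(C)(C)C)cc1O[Si](C)(C)C(C)(C)C)O
F4 | step 16 | ethyl (E)-3-[2,4-bis(tert-butyldimethylsilyloxy)phenyl]prop-2-enoate | CCOC(=O)/C=C/c1ccc(O[Si](C)(C)C(C)(C)C)cc1O[Si](C)(C)C(C)(C)C
F5 | step 16 | (E)-3-[2,4-bis(tert-butyldimethylsilyloxy)phenyl]prop-2-en-1-ol | OC/C=C/c1ccc(O[Si](C)(C)C(C)(C)C)cc1O[Si](C)(C)C(C)(C)C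
F6 | step 16 | (E)-3-[2,4-bis(tert-butyldimethylsilyloxy)phenyl]prop-2-en-1-yl methyl carbonate | COC(=O)OC/C=C/c1ccc(O[Si](C)(C)C(C)(C)C)cc1O[Si](C)(C)C(C)(C)C
F7 | step 16 | (1S)-1-[2,4-bis(tert-butyldimethylsilyloxy)phenyl]prop-2-en-1-yl ether of phenol 18 | C=C[C@@H](c1ccc(O[Si](C)(C)C(C)(C)C)cc1O[Si](C)(C)C(C)(C)C)Oc1cc(O[Si](C(C)C)(C(C)C)C(C)C)c(C[C@H](CC=C(C)C)C(C)(C)O[Si](CC)(CC)CC)c(OC)c1Br
F8 | step 16 | (3S)-3-[2,4-bis(tert-butyldimethylsilyloxy)phenyl]-3-{2-bromo-3-methoxy-4-[(2S)-5-methyl-2-(2-triethylsilyloxypropan-2-yl)hex-4-en-1-yl]-5-(triisopropylsilyloxy)phenoxy}propan-1-ol | OCC[C@@H](c1ccc(O[Si](C)(C)C(C)(C)C)cc1O[Si](C)(C)C(C)(C)C)Oc1cc(O[Si](C(C)C)(C(C)C)C(C)C)c(C[C@H](CC=C(C)C)C(C)(C)O[Si](CC)(CC)CC)c(OC)c1Br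
F9 | step 16 | (3S)-3-[2,4-bis(tert-butyldimethylsilyloxy)phenyl]-3-{2-bromo-3-methoxy-4-[(2S)-5-methyl-2-(2-triethylsilyloxypropan-2-yl)hex-4-en-1-yl]-5-(triisopropylsilyloxy)phenoxy}propanoic acid | OC(=O)C[C@@H](c1ccc(O[Si](C)(C)C(C)(C)C)cc1O[Si](C)(C)C(C)(C)C)Oc1cc(O[Si](C(C)C)(C(C)C)C(C)C)c(C[C@H](CC=C(C)C)C(C)(C)O[Si](CC)(CC)CC)c(OC)c1Br
F10 | step 10 | triethyl{3-methoxy-4-[(2S)-5-methyl-2-(2-triethylsilyloxypropan-2-yl)hex-4-en-1-yl]-5-(triisopropylsilyloxy)phenoxy}silane | COc1cc(O[Si](CC)(CC)CC)cc(O[Si](C(C)C)(C(C)C)C(C)C)c1C[C@H](CC=C(C)C)C(C)(C)O[Si](CC)(CC)CC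
F11 | step 10 | 3-methoxy-4-[(2S)-5-methyl-2-(2-triethylsilyloxypropan-2-yl)hex-4-en-1-yl]-5-(triisopropylsilyloxy)phenol | COc1cc(O)cc(O[Si](C(C)C)(C(C)C)C(C)C)c1C[C@H](CC=C(C)C)C(C)(C)O[Si](CC)(CC)CC
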